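**Retrosynthetic overview**
1. Numbering: C1 = oxolane carbon bearing i‑Pr, C2=C3 = E‑alkene, C4 = tertiary carbinol, C6 = ketone, C8 = CH(CH3), C11 = formyloxy carbon, C12 = oxolane carbon bearing CH3, C13–C14 = oxolane CH2CH2.
2. Enabling feature: on the oxolane ring (O, C1, C14, C13, C12) the two chain carbons C2 (sp2) and C11 (oxygenated) stand cis on the two fully substituted carbons. Reconnecting C2 to C11 gives a 7‑oxabicyclo[2.2.1]heptene enol ether, which is the Diels–Alder adduct of a flat 3‑silyloxy‑2,5‑dialkylfuran and an ethylene equivalent. The C11 oxygen is the group that polarises the furan.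
3. Late disconnections: formate ester, C6 ketone (from the alcohol), and the 14‑membered ring by ring‑closing metathesis at C9=C10 followed by diimide reduction. C7–C9 come from methyl (R)‑3‑hydroxy‑2‑methylpropanoate.
4. C3–C6 come from a vinylogous Horner–Wadsworth–Emmons reaction, then Sharpless epoxidation and hydride opening (sets C4). C11 is set by chelation‑controlled reduction of a vinyl ketone. C2‑CHO and C11‑CO2H arise by cleaving the C2–C11 bond of the bicyclic template.
5. Ring order: furan, then oxolane plus a temporary six‑membered carbocycle (both in the key step), then cleavage of the carbocycle, then the 14‑membered carbocycle last.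

Key step: step 4

Assumption: the sense of induction known for acrylates with the protonated (R)‑prolinol‑derived oxazaborolidine (diene adds to the Cα‑Re face) is taken to hold for furan 6; the enantiomeric catalyst is equally available.

**Step 1**
Reactants: 1 ethyl (S)‑lactate
Product: 2 ethyl (S)‑2‑[(tert‑butyldimethylsilyl)oxy]propanoate
Conditions: TBSCl, imidazole, DMF, 0 °C to rt
Reagents that add atoms: tert‑butyldimethylsilyl chloride, CC(C)(C)[Si](C)(C)Cl
Why: Standard silyl ether protection lets the ester act as acyl donor in step 2; the stereocentre is erased in step 3 and is of no consequence.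

**Step 2**
Reactants: 2 ethyl (S)‑2‑[(tert‑butyldimethylsilyl)oxy]propanoate; 3 3‑methylbutan‑2‑one
Product: 5 2‑methyl‑5‑(propan‑2‑yl)furan‑3(2H)‑one, via silyloxy 1,3‑diketone 4 (not isolated)
Conditions: LiN(iPr)2 (2.1 equiv), THF, −78 °C; add 2, −78 to 0 °C; then 3 M HCl, THF, rt
Reagents that add atoms: none
Why: Crossed Claisen condensation of the kinetic methyl‑side enolate gives the 1,3‑diketone, and acid removes the silyl group and cyclodehydrates the α′‑hydroxy‑1,3‑diketone to the 3(2H)‑furanone.

**Step 3**
Reactants: 5 2‑methyl‑5‑(propan‑2‑yl)furan‑3(2H)‑one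
Product: 6 triisopropyl{[2‑methyl‑5‑(propan‑2‑yl)furan‑3‑yl]oxy}silane
Conditions: TIPSOTf, Et3N, CH2Cl2, 0 °C; used promptly
Reagents that add atoms: triisopropylsilyl triflate, CC(C)[Si](C(C)C)(C(C)C)OS(=O)(=O)C(F)(F)F
Why: Soft enolisation with O‑silylation removes the acidic C2–H because this creates the aromatic 3‑silyloxyfuran.

**Step 4**
Reactants: 6 triisopropyl{[2‑methyl‑5‑(propan‑2‑yl)furan‑3‑yl]oxy}silane; 7 2,2,2‑trifluoroethyl acrylate
Product: 8 2,2,2‑trifluoroethyl (1S,2S,4S)‑4‑methyl‑1‑(propan‑2‑yl)‑5‑[(triisopropylsilyl)oxy]‑7‑oxabicyclo[2.2.1]hept‑5‑ene‑2‑carboxylate (ester endo)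
Conditions: (R)‑3,3‑diphenyl‑1‑(2‑methylphenyl)tetrahydro‑1H,3H‑pyrrolo[1,2‑c][1,3,2]oxazaborole (20 mol %), Tf2NH (18 mol %), CH2Cl2, −78 to −40 °C
Reagents that add atoms: none
Why: The protonated oxazaborolidine binds the acrylate carbonyl, and the furan adds through its two α‑carbons in a concerted but strongly asynchronous [4π+2π] cycloaddition in which the acrylate CH2 bonds first to the enol‑ether β‑carbon (future C12) and the ester‑bearing carbon then closes on the oxocarbenium‑like carbon (future C1). The closest known reaction types are the oxazaborolidinium‑catalysed enantioselective Diels–Alder reactions of furans with 2,2,2‑trifluoroethyl acrylate and of 2‑(triisopropylsilyloxy)‑1,3‑dienes with acrylates. Both rings close in one suprafacial event: the temporary carbocycle C1–C2=C11–C12–C13–C14 by the cycloaddition itself, and the oxolane O–C1–C14–C13–C12 because the furan oxygen becomes the one‑atom bridge. C1 and C12 are necessarily cis because both bonds form on one furan face, and their absolute configuration follows from three coupled elements: silyloxy‑directed "para" regiochemistry, endo orientation of the ester, and catalyst shielding of the acrylate Cα‑Si face; the C14 centre is temporary. Regio‑, endo/exo‑ and facial selectivity are all needed, because a regio‑ or exo‑isomer formed on the same acrylate face would give the enantiomeric core once the ester is removed. The 3‑silyloxy group secures the regiochemistry, low temperature and secondary orbital overlap secure the endo mode, and the minor isomers are constitutional isomers or diastereomers that can be removed here or by crystallisation of 10.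

**Step 5**
Reactants: 8 cycloadduct
Product: 10 (1R,2S,4S)‑4‑methyl‑5‑oxo‑1‑(propan‑2‑yl)‑7‑oxabicyclo[2.2.1]heptane‑2‑carboxylic acid, via keto ester 9 (not isolated)
Conditions: Bu4NF, AcOH, THF, 0 °C; then LiOH, THF/H2O, 0 °C; 1 M HCl to pH 3
Reagents that add atoms: lithium hydroxide, [Li+].[OH-]
Why: Buffered protodesilylation of the silyl enol ether gives a saturated ketone that cannot undergo retro‑Diels–Alder reaction, and the activated trifluoroethyl ester is saponified under conditions too mild for β‑elimination of the oxygen bridge.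

**Step 6**
Reactants: 10 keto acid
Product: 12 (1S,4R)‑1‑methyl‑4‑(propan‑2‑yl)‑7‑oxabicyclo[2.2.1]heptan‑2‑one, via thiohydroxamate ester 11 (not isolated)
Conditions: 1‑hydroxypyridine‑2(1H)‑thione, DCC, CH2Cl2, 0 °C, dark; then t‑BuSH, hν (tungsten lamp), rt
Reagents that add atoms: 1‑hydroxypyridine‑2(1H)‑thione, ON1C=CC=CC1=S (in 11 only)
Why: Barton reductive decarboxylation turns the acrylate into a net ethylene unit; at the ketone stage the C14 radical has no alkene for a homoallyl–cyclopropylcarbinyl rearrangement, and a β‑alkoxy radical does not fragment.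

**Step 7**
Reactants: 12 bicyclic ketone
Product: 14 (2S,5S)‑5‑formyl‑2‑methyl‑5‑(propan‑2‑yl)oxolane‑2‑carboxylic acid, via trimethylsilyl enol ether 13 (not isolated)
Conditions: LiN(iPr)2, TMSCl (internal quench), THF, −78 °C; pentane filtration; O3, CH2Cl2, −78 °C; Me2S; H2O
Reagents that add atoms: ozone, O=[O+][O-]; chlorotrimethylsilane, C[Si](C)(C)Cl (in 13 only)
Why: Only C2 can be enolised because C12 is a quaternary bridgehead, and ozonolysis of the silyl enol ether cleaves the template bond C2–C11 into differentiated termini (C2 aldehyde, C11 acid) that are cis on the oxolane; the enolate is kept at −78 °C to avoid opening of the bridge.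

**Step 8**
Reactants: 14 aldehyde acid; 15 triethyl 3‑methyl‑4‑phosphonocrotonate (commercial E/Z mixture; both isomers give the same anion)
Product: 16 (2S,5S)‑5‑[(1E,3E)‑5‑ethoxy‑3‑methyl‑5‑oxopenta‑1,3‑dien‑1‑yl]‑2‑methyl‑5‑(propan‑2‑yl)oxolane‑2‑carboxylic acid
Conditions: LiN(SiMe3)2 (2.3 equiv in total), THF/DMPU, −78 to 0 °C; 1 M HCl work‑up
Reagents that add atoms: none
Why: In the vinylogous Horner–Wadsworth–Emmons olefination (acid carried as its lithium salt), the planar stabilised anion tolerates the neopentylic aldehyde and reversible addition leads to the E‑alkene at C2=C3, installing C3–C6 and the C4 methyl at once.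

**Step 9**
Reactants: 16 dienoate acid; 17 tributyl(vinyl)stannane
Product: 19 ethyl (2E,4E)‑3‑methyl‑5‑[(2S,5S)‑5‑methyl‑5‑(prop‑2‑enoyl)‑2‑(propan‑2‑yl)oxolan‑2‑yl]penta‑2,4‑dienoate, via acid chloride 18 (not isolated)
Conditions: 1‑chloro‑N,N,2‑trimethylprop‑1‑en‑1‑amine, CH2Cl2, 0 °C; then 17, Pd2(dba)3 (2.5 mol %), P(2‑furyl)3, THF, CO balloon, rt
Reagents that add atoms: 1‑chloro‑N,N,2‑trimethylprop‑1‑en‑1‑amine, CC(C)=C(Cl)N(C)C (chlorine in 18 only)
Why: Neutral chlorination followed by Stille acylation (oxidative addition to zerovalent palladium, transmetalation, reductive elimination) forms the vinyl ketone without touching the dienoate, and the CO atmosphere suppresses decarbonylation.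

**Step 10**
Reactants: 19 vinyl ketone
Product: 20 ethyl (2E,4E)‑5‑{(2S,5S)‑5‑[(1R)‑1‑hydroxyprop‑2‑en‑1‑yl]‑5‑methyl‑2‑(propan‑2‑yl)oxolan‑2‑yl}‑3‑methylpenta‑2,4‑dienoate
Conditions: Zn(BH4)2, Et2O, −78 to −30 °C; aq. NH4Cl
Reagents that add atoms: none
Why: In this chelation‑controlled (Cram chelate) 1,2‑reduction, zinc ties the ketone oxygen to the oxolane oxygen and hydride attacks from the face flanked by the C12 methyl rather than by ring carbon C13, which sets 11R; esters are inert to the reagent.

**Step 11**
Reactants: 20 allylic alcohol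
Product: 21 C11 triethylsilyl ether of 20
Conditions: TESOTf, 2,6‑lutidine, CH2Cl2, −78 to 0 °C
Reagents that add atoms: triethylsilyl triflate, CC[Si](CC)(CC)OS(=O)(=O)C(F)(F)F
Why: Silyl triflate protection of the hindered alcohol keeps this second allylic alcohol out of the epoxidation in step 13; at this neopentylic site a triethylsilyl ether is robust yet removable under mild conditions.

**Step 12**
Reactants: 21 silyl ether dienoate
Product: 22 (2E,4E)‑dienol (C6 primary alcohol)
Conditions: iBu2AlH (2.5 equiv), CH2Cl2, −78 °C; Rochelle salt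
Reagents that add atoms: none
Why: 1,2‑Reduction of the conjugated ester by the aluminium hydride gives the allylic alcohol without affecting the alkenes or the silyl ether.

**Step 13**
Reactants: 22 dienol
Product: 23 (4R,5R)‑epoxy alcohol
Conditions: Ti(OiPr)4 (10 mol %), D‑(−)‑diethyl tartrate (12 mol %), t‑BuOOH, 4 Å sieves, CH2Cl2, −20 °C
Reagents that add atoms: tert‑butyl hydroperoxide, CC(C)(C)OO
Why: Sharpless asymmetric epoxidation oxidises only the alkene of the free allylic alcohol, and the D‑tartrate delivers oxygen in the sense that gives (2R,3R)‑epoxides from E‑allylic alcohols, so the C4–O bond is set under reagent control.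

**Step 14**
Reactants: 23 epoxy alcohol
Product: 24 (4S)‑1,3‑diol (C4 tertiary OH, C6 primary OH)
Conditions: NaAlH2(OCH2CH2OMe)2, THF, 0 °C
Reagents that add atoms: none
Why: In this directed reductive opening of a 2,3‑epoxy alcohol, the C6‑bound aluminate delivers hydride intramolecularly to the secondary carbon C5, giving the 1,3‑diol while the C4–O bond and its configuration stay untouched.

**Step 15**
Reactants: 24 diol
Product: 25 (3S,4E)‑β‑hydroxy aldehyde (C6 aldehyde), used crude
Conditions: TEMPO (2,2,6,6‑tetramethylpiperidin‑1‑oxyl, 10 mol %), PhI(OAc)2, CH2Cl2, rt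
Reagents that add atoms: none
Why: The oxoammonium‑mediated oxidation is selective for the primary alcohol, and the tertiary allylic alcohol cannot be oxidised.

**Step 16**
Reactants: 26 methyl (R)‑3‑hydroxy‑2‑methylpropanoate
Product: 27 methyl (R)‑3‑[(tert‑butyldimethylsilyl)oxy]‑2‑methylpropanoate
Conditions: TBSCl, imidazole, CH2Cl2, rt
Reagents that add atoms: tert‑butyldimethylsilyl chloride, CC(C)(C)[Si](C)(C)Cl
Why: Routine silyl protection; the chiral‑pool stereocentre becomes C8.

**Step 17**
Reactants: 27 silyl ether ester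
Product: 28 (R)‑3‑[(tert‑butyldimethylsilyl)oxy]‑2‑methylpropanal
Conditions: iBu2AlH (1.05 equiv), CH2Cl2, −78 °C; Rochelle salt
Reagents that add atoms: none
Why: The partial ester reduction stops at the tetrahedral aluminium hemiacetal at −78 °C, so the aldehyde is released only on work‑up and is used at once to avoid epimerisation.

**Step 18**
Reactants: 28 aldehyde
Product: 29 (S)‑tert‑butyl(dimethyl)[(2‑methylbut‑3‑en‑1‑yl)oxy]silane
Conditions: Ph3PCH3Br, NaN(SiMe3)2, THF, −78 to 0 °C
Reagents that add atoms: methyltriphenylphosphonium bromide, C[P+](c1ccccc1)(c1ccccc1)c1ccccc1.[Br-]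
Why: Wittig methylenation at low temperature is faster than enolisation of the α‑branched aldehyde, so the stereocentre is retained.

**Step 19**
Reactants: 29 silyl ether alkene
Product: 30 (S)‑4‑bromo‑3‑methylbut‑1‑ene
Conditions: Ph3PBr2, CH2Cl2, 0 °C to rt
Reagents that add atoms: dibromotriphenylphosphorane, BrP(Br)(c1ccccc1)(c1ccccc1)c1ccccc1
Why: Appel‑type direct conversion of a primary silyl ether into the bromide proceeds by SN2 collapse of the alkoxyphosphonium bromide, avoids isolating the volatile alcohol and leaves the adjacent stereocentre untouched.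

**Step 20**
Reactants: 25 β‑hydroxy aldehyde; 30 (S)‑4‑bromo‑3‑methylbut‑1‑ene
Product: 32 seco‑diene diol (C6 epimers), via Grignard reagent 31 (not isolated)
Conditions: Mg, THF, rt; then 25 (31 in 2.5‑fold excess), −78 °C; aq. NH4Cl
Reagents that add atoms: magnesium, [Mg] (in 31 only)
Why: In this Grignard addition the first equivalent deprotonates C4–OH and the second adds to the aldehyde faster than retro‑aldol cleavage at −78 °C; the new C6 centre is destroyed in step 23, so its configuration does not matter.

**Step 21**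
Reactants: 32 seco‑diene diol
Product: 33 14‑membered C9=C10 cycloalkene (E/Z and C6 epimers)
Conditions: second‑generation Grubbs catalyst RuCl2(=CHPh)(PCy3)(H2IMes) (10 mol %), CH2Cl2 (1 mM), reflux
Reagents that add atoms: none
Why: In the ring‑closing metathesis the catalyst loads on the less hindered C9 vinyl group and closes on the C10 vinyl group, the C2=C3 alkene between two fully substituted carbons is inert, and loss of ethene drives the closure.

**Step 22**
Reactants: 33 cycloalkene
Product: 34 saturated C9–C10 macrocycle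
Conditions: 2‑nitrobenzenesulfonohydrazide, Et3N, CH2Cl2, rt
Reagents that add atoms: none
Why: Diimide reduction is governed by steric access, so the C9=C10 alkene is reduced while the C2=C3 alkene flanked by C1 and C4 is spared, and no hydrogenolysis of the allylic alcohol can occur.

**Step 23**
Reactants: 34 macrocyclic diol
Product: 35 C6 ketone
Conditions: Dess–Martin periodinane, NaHCO3, CH2Cl2, 0 °C to rt
Reagents that add atoms: none
Why: Dess–Martin oxidation under buffered neutral conditions converts the only free secondary alcohol into the ketone without dehydration or retro‑aldol cleavage of the β‑hydroxy ketone.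

**Step 24**
Reactants: 35 silyl ether ketone
Product: 36 C11 alcohol
Conditions: HF·pyridine, pyridine, THF, 0 °C
Reagents that add atoms: none
Why: Buffered fluoride cleavage of the triethylsilyl ether avoids both basic conditions (retro‑aldol, elimination) and strongly acidic conditions (ionisation of the tertiary allylic alcohol).

**Step 25**
Reactants: 36 C11 alcohol
Product: 37 target CNP0176107.1
Conditions: acetic formic anhydride, pyridine, CH2Cl2, −20 to 0 °C
Reagents that add atoms: acetic formic anhydride, CC(=O)OC=O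
Why: O‑Formylation with the small mixed anhydride acylates the secondary C11 alcohol faster than the tertiary C4 alcohol, and the labile formate is installed last.

**Compound list**
1 | ethyl (S)‑lactate | C[C@H](O)C(=O)OCC | starting material
2 | ethyl (S)‑2‑[(tert‑butyldimethylsilyl)oxy]propanoate | C[C@H](O[Si](C)(C)C(C)(C)C)C(=O)OCC | intermediate
3 | 3‑methylbutan‑2‑one | CC(=O)C(C)C | starting material
4 | (S)‑2‑[(tert‑butyldimethylsilyl)oxy]‑6‑methylheptane‑3,5‑dione | C[C@H](O[Si](C)(C)C(C)(C)C)C(=O)CC(=O)C(C)C | intermediate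
5 | 2‑methyl‑5‑(propan‑2‑yl)furan‑3(2H)‑one (C2 labile through the enol, configuration immaterial) | CC1OC(C(C)C)=CC1=O | intermediate
6 | triisopropyl{[2‑methyl‑5‑(propan‑2‑yl)furan‑3‑yl]oxy}silane | Cc1oc(C(C)C)cc1O[Si](C(C)C)(C(C)C)C(C)C | intermediate
7 | 2,2,2‑trifluoroethyl acrylate | C=CC(=O)OCC(F)(F)F | starting material
8 | endo cycloadduct, (1S,2S,4S) | CC(C)[C@]12C=C(O[Si](C(C)C)(C(C)C)C(C)C)[C@](C)(C[C@@H]1C(=O)OCC(F)(F)F)O2 | intermediate
9 | keto trifluoroethyl ester, (1R,2S,4S) | CC(C)[C@]12CC(=O)[C@](C)(C[C@@H]1C(=O)OCC(F)(F)F)O2 | intermediate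
10 | keto acid, (1R,2S,4S) | CC(C)[C@]12CC(=O)[C@](C)(C[C@@H]1C(=O)O)O2 | intermediate
11 | 2‑thioxopyridin‑1(2H)‑yl ester of 10 | CC(C)[C@]12CC(=O)[C@](C)(C[C@@H]1C(=O)ON3C=CC=CC3=S)O2 | intermediate
12 | (1S,4R)‑1‑methyl‑4‑(propan‑2‑yl)‑7‑oxabicyclo[2.2.1]heptan‑2‑one | CC(C)[C@]12CC(=O)[C@](C)(CC1)O2 | intermediate
13 | trimethylsilyl enol ether of 12, (1S,4S) | CC(C)[C@]12C=C(O[Si](C)(C)C)[C@](C)(CC1)O2 | intermediate
14 | (2S,5S)‑5‑formyl‑2‑methyl‑5‑(propan‑2‑yl)oxolane‑2‑carboxylic acid | CC(C)[C@]1(C=O)CC[C@@](C)(C(=O)O)O1 | intermediate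
15 | triethyl 3‑methyl‑4‑phosphonocrotonate (E isomer drawn) | CCOC(=O)/C=C(\C)CP(=O)(OCC)OCC | starting material
16 | (2E,4E)‑dienoate acid | CC(C)[C@]1(/C=C/C(C)=C/C(=O)OCC)CC[C@@](C)(C(=O)O)O1 | intermediate
17 | tributyl(vinyl)stannane | C=C[Sn](CCCC)(CCCC)CCCC | starting material
18 | acid chloride of 16 | CC(C)[C@]1(/C=C/C(C)=C/C(=O)OCC)CC[C@@](C)(C(=O)Cl)O1 | intermediate
19 | C11 vinyl ketone | CC(C)[C@]1(/C=C/C(C)=C/C(=O)OCC)CC[C@@](C)(C(=O)C=C)O1 | intermediate
20 | (11R)‑allylic alcohol | CC(C)[C@]1(/C=C/C(C)=C/C(=O)OCC)CC[C@@](C)([C@H](O)C=C)O1 | intermediate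
21 | C11 triethylsilyl ether | CC(C)[C@]1(/C=C/C(C)=C/C(=O)OCC)CC[C@@](C)([C@H](O[Si](CC)(CC)CC)C=C)O1 | intermediate
22 | (2E,4E)‑dienol | CC(C)[C@]1(/C=C/C(C)=C/CO)CC[C@@](C)([C@H](O[Si](CC)(CC)CC)C=C)O1 | intermediate
23 | (4R,5R)‑epoxy alcohol | CC(C)[C@]1(/C=C/[C@@]2(C)O[C@@H]2CO)CC[C@@](C)([C@H](O[Si](CC)(CC)CC)C=C)O1 | intermediate
24 | (4S)‑1,3‑diol | CC(C)[C@]1(/C=C/[C@@](C)(O)CCO)CC[C@@](C)([C@H](O[Si](CC)(CC)CC)C=C)O1 | intermediate
25 | (4S)‑β‑hydroxy aldehyde | CC(C)[C@]1(/C=C/[C@@](C)(O)CC=O)CC[C@@](C)([C@H](O[Si](CC)(CC)CC)C=C)O1 | intermediate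
26 | methyl (R)‑3‑hydroxy‑2‑methylpropanoate | OC[C@@H](C)C(=O)OC | starting material
27 | methyl (R)‑3‑[(tert‑butyldimethylsilyl)oxy]‑2‑methylpropanoate | CC(C)(C)[Si](C)(C)OC[C@@H](C)C(=O)OC | intermediate
28 | (R)‑3‑[(tert‑butyldimethylsilyl)oxy]‑2‑methylpropanal | CC(C)(C)[Si](C)(C)OC[C@@H](C)C=O | intermediate
29 | (S)‑tert‑butyl(dimethyl)[(2‑methylbut‑3‑en‑1‑yl)oxy]silane | CC(C)(C)[Si](C)(C)OC[C@@H](C)C=C | intermediate
30 | (S)‑4‑bromo‑3‑methylbut‑1‑ene | BrC[C@@H](C)C=C | intermediate
31 | [(S)‑2‑methylbut‑3‑en‑1‑yl]magnesium bromide | Br[Mg]C[C@@H](C)C=C | intermediate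
32 | seco‑diene diol (C6 epimers) | CC(C)[C@]1(/C=C/[C@@](C)(O)CC(O)C[C@@H](C)C=C)CC[C@@](C)([C@H](O[Si](CC)(CC)CC)C=C)O1 | intermediate
33 | macrocyclic C9=C10 alkene (E/Z, C6 epimers) | CC(C)[C@]12/C=C/[C@@](C)(O)CC(O)C[C@@H](C)C=C[C@@H](O[Si](CC)(CC)CC)[C@](C)(CC1)O2 | intermediate
34 | macrocyclic diol, C9–C10 saturated (C6 epimers) | CC(C)[C@]12/C=C/[C@@](C)(O)CC(O)C[C@@H](C)CC[C@@H](O[Si](CC)(CC)CC)[C@](C)(CC1)O2 | intermediate
35 | C6 ketone, C11 silyl ether | CC(C)[C@]12/C=C/[C@@](C)(O)CC(=O)C[C@@H](C)CC[C@@H](O[Si](CC)(CC)CC)[C@](C)(CC1)O2 | intermediate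
36 | C11 alcohol | CC(C)[C@]12/C=C/[C@@](C)(O)CC(=O)C[C@@H](C)CC[C@@H](O)[C@](C)(CC1)O2 | intermediate
37 | CNP0176107.1, (1S,2E,4S,8S,11R,12S) | CC(C)[C@]12/C=C/[C@@](C)(O)CC(=O)C[C@@H](C)CC[C@@H](OC=O)[C@](C)(CC1)O2 | target

**Totals:** 25 steps. The longest linear sequence is 21 steps (steps 1–15 and 20–25); steps 16–19 form the side branch.

**Steps most likely to fail**

1. **Step 4.** The acidic catalyst may protodesilylate furan 6. The addition may also stop after the first bond (Michael‑type diversion), or endo and facial selectivity may erode. The fallback sets out from 6 and replaces catalyst control by a covalent auxiliary under neutral conditions. Furan 6 undergoes an uncatalysed cycloaddition (neat, 40 °C) with commercial (R)‑pantolactone acrylate. The adducts of the two furan faces are then diastereomers and are separated by chromatography or crystallisation. The isomer with the required core, pantolactone ester cycloadduct F1, is treated under the conditions of step 5 and comes back to the route at 10.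

2. **Step 21.** The neopentylic C10 vinyl group may engage too slowly, so that intermolecular metathesis at the C9 vinyl group leads to oligomers. The fallback sets out from 32 and closes the same bond by carbonyl coupling:
   - The 1,3‑diol is masked with 2,2‑dimethoxypropane and pyridinium p‑toluenesulfonate as seco‑diene acetonide F2.
   - Both monosubstituted vinyl groups are cleaved by Lemieux–Johnson oxidation (OsO4, N‑methylmorpholine N‑oxide, then NaIO4) to acetonide dialdehyde F3; the hindered C2=C3 alkene is spared.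
   - An intramolecular McMurry coupling with low‑valent titanium (TiCl4, Zn, pyridine, DME, reflux, slow addition) gives macrocyclic acetonide alkene F4.
   - Methanolysis with pyridinium p‑toluenesulfonate at 0 °C, which the neopentylic C11 silyl ether should survive, comes back to the route at 33.

3. **Step 10.** The zinc chelate may form incompletely, giving poor facial selectivity at C11, or conjugate reduction of the vinyl ketone may compete. The fallback sets out from 19 and replaces substrate control by reagent control. It is a Corey–Bakshi–Shibata reduction with (S)‑1‑methyl‑3,3‑diphenyltetrahydro‑1H,3H‑pyrrolo[1,2‑c][1,3,2]oxazaborole and catecholborane in toluene at −78 °C. The quaternary C12 side acts as the large group and the vinyl as the small group, which should give the (R)‑carbinol. The fallback comes back to the route at 20 and makes no new compound.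

**Further compounds**
F1 | step 4 | (R)‑pantolactone ester cycloadduct (endo, core as in 8) | CC(C)[C@]12C=C(O[Si](C(C)C)(C(C)C)C(C)C)[C@](C)(C[C@@H]1C(=O)O[C@H]3C(=O)OCC3(C)C)O2
F2 | step 21 | seco‑diene acetonide (C6 epimers) | CC(C)[C@]1(/C=C/[C@]2(C)CC(C[C@@H](C)C=C)OC(C)(C)O2)CC[C@@](C)([C@H](O[Si](CC)(CC)CC)C=C)O1
F3 | step 21 | acetonide dialdehyde (C9 and C10 aldehydes) | CC(C)[C@]1(/C=C/[C@]2(C)CC(C[C@@H](C)C=O)OC(C)(C)O2)CC[C@@](C)([C@H](O[Si](CC)(CC)CC)C=O)O1
F4 | step 21 | macrocyclic acetonide alkene | CC(C)[C@]12/C=C/[C@]3(C)CC(C[C@@H](C)C=C[C@@H](O[Si](CC)(CC)CC)[C@](C)(CC1)O2)OC(C)(C)O3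
F0 | step 10 | none | none
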